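Start with the easy step: pre-initiator turns into initiator on its own, a first-order clock with a half-life of 1.6 h, whatever else the vessel holds. Initiator then takes a free monomer and becomes a living end, and a living end goes on taking free monomer and stays living.

in all of them: pre-initiator 6.0 mM
- alder: free monomer 0.076 M; a single well-mixed tank run continuously and read at steady state, 4.0 h in it on average
- cedar: free monomer 0.076 M; everything together in a closed stirred flask, run for 4.0 h; time 4.0 h
- birch: free monomer 0.076 M (fed, over 3.20 h); all but free monomer at the start; free monomer goes in evenly over 3.20 h, the run ends at 4.0 h; time 4.0 h

* the set-up with the highest amount of monomer in chains at the outlet or at the end, in percent of the free monomer put in ("none" if the first two lie within 2 percentage points) (alder / cedar / birch / none)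
* amount of monomer in chains at the outlet or at the end, in percent of the free monomer put in, alder
* amount of monomer in chains at the outlet or at the end, in percent of the free monomer put in, cedar
* amount of monomer in chains at the outlet or at the end, in percent of the free monomer put in, birch

- the stated concentrations are those of everything mixed, before any reaction; amounts are the same in each set-up
- the feed brings no volume worth counting
- run time (cedar): 4.0 h

Now set the clocks in a row, fastest first. If the whole pre-initiator charge stood as living ends, free monomer would have a half-life of 0.309 h. Initiator at the charged free monomer has 0.62 h, pre-initiator has 1.6 h, and the run or average stay is 4.0 h. A full charge of living ends would therefore use free monomer quicker than the charged free monomer uses initiator. Pre-initiator is slower than both, and the run or stay spans 2.53 of its half-lives, so ends are still arriving at the end of it.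

Follow one free monomer through alder. A pre-initiator there reacts or leaves, and the odds give 63.7% reacted. Guess that 25.0% of the free monomer charge stands free in alder's tank; an initiator then faces the same kind of fork, and 52.8% of it becomes living ends. So living ends in alder hold 33.6% of the pre-initiator charge. A free monomer's chance per unit time of meeting a living end, times its stay, gives 3.02, the hit number: the hits it would collect if it survived them. In alder, hits on initiator come to 3.51% of hits on living ends, so I leave them out.

In alder's tank, hit against leave is a fork with odds of the hit number to one. The share leaving alder unhit is 24.9%, which returns my guess, and I commit to 75.1% in chains for alder. In cedar's closed flask a free monomer stays the full 4.0 h, so the unhit share falls exponentially with the hit number summed over the run. Cedar's ends rise from zero, so I do not reckon its hit number by hand, and birch I leave open.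

The forecast says cedar, with 75.5% for alder, 92.8% for cedar and 82% for birch, on the ground that “the closed flask, with all its monomer present from the start” converts the most. My alder figure is a little lower than its figure.

The simulation gives cedar as best, with 75.6% for alder, 92.8% for cedar and 82.3% for birch.

    pre-initiator → initiator (k1 = 0.00731 min⁻¹)
    free monomer + initiator → living end + monomer in chains (k2 = 0.245 L mol⁻¹ min⁻¹)
    free monomer + living end → monomer in chains + living end, rate k3*[living end]*[free monomer] (k3 = 6.24 L mol⁻¹ min⁻¹)

Read through the tank's fork, alder's free monomer at 24.4% of the charge gives a hit number of 3.09, hits on initiator included, against my 3.02. Read through the exponential law, cedar's result gives 2.64, hits on initiator included, so cedar's free monomer collects fewer hits than alder's, and yet cedar ends with less of it free, 7.20% of the charge against 24.4%.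

The rate constants come from no measurement; the flask was simulated.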